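Atoms carry the numbers of the target SMILES. Ring A (C4, C5, C6, C12, C13) and its acetyl group (C1, C2) are read as a ring-contracted 1-methylcyclohexene, so rings A and B go back to a [4+2] adduct of a diene at C6 (C6=C5–C2=C4) with the prenyl alkene C12=C13 held on C9. In one operation methacrolein condenses at C6 of the enantiopure dearomatised acylphloroglucinol 7, (S)-2-isobutyryl-4-methyl-4-prenylcyclohexane-1,3,5-trione, and the resulting diene closes ring B and the cyclohexene, forming C5–C6, C6–C12 and C4–C13 and setting C6 and C12. Alkene cleavage with aldol reclosure, reduction and prenylation at C18 complete the target.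

Key step: step 5

Remark 1: the C4 epimer of the target, with the acetyl group cis to H-12 on the face of ring A turned away from ring B, is taken to be the thermodynamically favoured one, so that equilibration can set C4.
Remark 2: which antipode of the ligand in step 3 gives the (S) centre cannot be predicted with certainty; the (R,R) ligand is written and the (S,S) ligand is used if the sense proves opposite.

Step 1
Reactants: 1 2-methylphloroglucinol; 2 isobutyryl chloride
Product: 3 1-(2,4,6-trihydroxy-3-methylphenyl)-2-methylpropan-1-one
Conditions: AlCl3 (3.5 equiv), PhNO2/CH2Cl2, 0 °C to rt; aq. HCl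
Reagents that add atoms: none
Why: Friedel–Crafts acylation of a highly activated arene whose two free positions are equivalent, the first acyl group deactivating the ring against a second.

Step 2
Reactants: 3 1-(2,4,6-trihydroxy-3-methylphenyl)-2-methylpropan-1-one
Product: 4 1-(3-chloro-2,4,6-trihydroxy-5-methylphenyl)-2-methylpropan-1-one
Conditions: SO2Cl2 (1.05 equiv), CHCl3, EtOH (cat.), 0 °C to rt
Reagents that add atoms: sulfuryl chloride, O=S(=O)(Cl)Cl
Why: Electrophilic aromatic chlorination at the only ring carbon that still bears hydrogen, routine for acylphloroglucinols; the chlorine blocks this carbon so that step 3 can only alkylate the methyl-bearing carbon.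

Step 3
Reactants: 4 1-(3-chloro-2,4,6-trihydroxy-5-methylphenyl)-2-methylpropan-1-one; 5 prenyl acetate
Product: 6 6-chloro-2-isobutyryl-4-methyl-4-prenylcyclohexane-1,3,5-trione (dienol form; quaternary carbon as in 7)
Conditions: Pd2(dba)3·CHCl3 (2.5 mol%), (R,R)-N,N'-(cyclohexane-1,2-diyl)bis[2-(diphenylphosphanyl)benzamide] (7.5 mol%), prenyl acetate (1.05 equiv), Et3N (2.2 equiv), CH2Cl2, rt
Reagents that add atoms: none
Why: Asymmetric allylic alkylation of the Tsuji–Trost type run as a dearomatisation: the phenolate attacks the unsubstituted terminus of the π-prenyl palladium complex through its methyl-bearing carbon (the acyl- and chlorine-bearing carbons are deactivated and O-prenyl ethers re-ionise), and the chiral ligand pocket selects the face of that carbon and so sets C9.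

Step 4
Reactants: 6 6-chloro-2-isobutyryl-4-methyl-4-prenylcyclohexane-1,3,5-trione
Product: 7 (S)-2-isobutyryl-4-methyl-4-prenylcyclohexane-1,3,5-trione (enol form)
Conditions: Zn dust (5 equiv), AcOH/THF, rt
Reagents that add atoms: none
Why: Reductive dehalogenation of an α-chloro-β-dicarbonyl compound by zinc in acetic acid, which leaves the prenyl alkene and the non-enolisable quaternary centre C9 untouched.

Step 5
Reactants: 7 (S)-2-isobutyryl-4-methyl-4-prenylcyclohexane-1,3,5-trione; 8 methacrolein
Product: 10 tricyclic methylcyclohexene adduct, via dienyl trione 9 (not isolated)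
Conditions: methacrolein (3 equiv, in portions), ethylenediammonium diacetate (20 mol%), BHT (cat.), 4 Å MS, toluene, 40 °C, then 130 °C (sealed tube)
Reagents that add atoms: none
Why: The ammonium acetate condenses the aldehyde with the nucleophilic C6 of the enolised trione (Knoevenagel condensation, C5–C6), and the dienyl trione 9, an electron-poor 1,1-diacyl diene (C6=C5–C2=C4), then adds the electron-rich prenyl alkene in a thermal intramolecular Diels–Alder reaction of inverse electron demand, forming C6–C12 and C4–C13. The closest known reaction types are the domino Knoevenagel/intramolecular cycloadditions of cyclic 1,3-diones with aldehydes and the thermal cyclisation of nona-1,3,8-trien-5-ones to hydrindenones. Ring B closes through the C6–C12 bond as the five-membered tether ring of a fused (type 1) intramolecular cycloaddition, exo to the C6=C5 bond and bridging ring C into a bicyclo[3.2.1]octane, and the cyclohexene closes as the [4+2] ring itself by suprafacial addition across C6 and C4. C6 is set by C9, because the C11–C12 arm can reach only the face of ring C on which it stands, and C12 is set by the three-atom tether (C7, C9, C11), which lets C13 lie over C4 only when the diene is folded toward C7, so that C13 ends exo and syn to the C7 bridge. The step needs periselectivity for the carbon diene: hetero-Diels–Alder addition through O8 or O30 would give a bridgehead enol ether, whereas the 2H-pyran from oxa-6π closure, the conjugate adduct of methacrolein and the bis-trione adduct all re-open under the amine salt at 130 °C, leaving the all-carbon adduct as the only sink. The tether also overrides the electronically preferred orientation (C12 to C4), for which no strain-free transition state exists.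

Step 6
Reactants: 10 tricyclic methylcyclohexene adduct
Product: 12 acetylcyclopentene triketone, via keto aldehyde 11 (not isolated)
Conditions: O3, CH2Cl2, −78 °C (Sudan red 7B as indicator); PPh3, −78 °C to rt; then TsOH·H2O (20 mol%), 4 Å MS, toluene, 70 °C
Reagents that add atoms: ozone, [O-][O+]=O
Why: Ozonolysis of the only non-enolic alkene with phosphine work-up in an alcohol-free medium (which spares the retro-Claisen-prone formyl group on C6), followed by acid-catalysed intramolecular aldol condensation in which the non-enolisable aldehyde C5 is attacked by the more substituted enol (C2=C4) of the methyl ketone in a 5-exo closure preferred over a seven-membered one; no stereocentre is touched.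

Step 7
Reactants: 12 acetylcyclopentene triketone
Product: 14 acetylcyclopentane triketone (C4 as in the target), via C4-epimeric ketone 13 (not isolated)
Conditions: H2 (1–3 atm), Pd/C (10 wt%), EtOAc, rt; filter; DBU (3 equiv), toluene, 60 °C; dilute HCl wash
Reagents that add atoms: none
Why: Heterogeneous catalytic hydrogenation of the enone, expected mainly from the face away from ring B, followed by epimerisation through the C4 enolate with a non-nucleophilic amidine (no retro-Claisen opening at C7), which should place the acetyl group on the thermodynamically preferred face cis to H-12 and so set C4.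

Step 8
Reactants: 14 acetylcyclopentane triketone; 5 prenyl acetate
Product: 15 CNP0322535.2 (target)
Conditions: Pd(PPh3)4 (5 mol%), prenyl acetate (1.5 equiv), Et3N (1.5 equiv), THF, 45 °C
Reagents that add atoms: none
Why: Tsuji–Trost allylation of a stabilised tricarbonyl carbanion, in which O-prenyl enol ethers re-ionise so that the C-prenyl product accumulates, attack occurs at the unhindered CH2 terminus, and the electrophile reaches C18 from the face syn to the one-carbon C7 bridge and away from the C11–C12 bridge, which sets C18 as in the target.

Compound list
1 | 2-methylphloroglucinol (2-methylbenzene-1,3,5-triol) | Cc1c(O)cc(O)cc1O | starting material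
2 | isobutyryl chloride | CC(C)C(Cl)=O | starting material
3 | 1-(2,4,6-trihydroxy-3-methylphenyl)-2-methylpropan-1-one | CC(C)C(=O)c1c(O)cc(O)c(C)c1O | intermediate
4 | 1-(3-chloro-2,4,6-trihydroxy-5-methylphenyl)-2-methylpropan-1-one | CC(C)C(=O)c1c(O)c(C)c(O)c(Cl)c1O | intermediate
5 | prenyl acetate (3-methylbut-2-en-1-yl acetate) | CC(C)=CCOC(C)=O | starting material
6 | 4-chloro-3,5-dihydroxy-6-methyl-6-(3-methylbut-2-en-1-yl)-2-(2-methylpropanoyl)cyclohexa-2,4-dien-1-one (dienol form of the 6-chloro derivative of 7; quaternary carbon arranged as in 7) | CC(C)C(=O)C1=C(O)C(Cl)=C(O)[C@](C)(CC=C(C)C)C1=O | intermediate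
7 | (4S)-4-methyl-4-(3-methylbut-2-en-1-yl)-2-(2-methylpropanoyl)cyclohexane-1,3,5-trione, enol form | CC(C)C(=O)C1=C(O)CC(=O)[C@](C)(CC=C(C)C)C1=O | intermediate
8 | methacrolein | CC(=C)C=O | starting material
9 | 6-(2-methylprop-2-en-1-ylidene) derivative of 7, enol form, isopropenyl group cis to the C7 carbonyl (the reacting isomer) | CC(=C)/C=C1\C(=O)[C@](C)(CC=C(C)C)C(=O)C(C(=O)C(C)C)=C1O | intermediate (not isolated)
10 | tricyclic adduct: bicyclo[3.2.1]octane (rings B and C, bridgeheads C6 and C9, C7 carbonyl as one-carbon bridge) fused across C6–C12 to a 1-methylcyclohexene (C2=C5); C13 exo on the two-carbon bridge, syn to C7; triketone enolised (C18=C29–OH) | CC1=C[C@]23C(=O)[C@](C)(C[C@@H]2C(C)(C)C1)C(=O)C(C(=O)C(C)C)=C3O | intermediate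
11 | keto aldehyde from cleavage of C2=C5: formyl group on C6, 2-methyl-4-oxopentan-2-yl chain on C12, configuration as in 10 | O=C[C@]12C(=O)[C@](C)(C[C@@H]1C(C)(C)CC(C)=O)C(=O)C(C(=O)C(C)C)=C2O | intermediate (not isolated)
12 | acetylcyclopentene triketone: ring A closed with C4=C5, acetyl on C4, otherwise as 10 | CC(=O)C1=C[C@]23C(=O)[C@](C)(C[C@@H]2C1(C)C)C(=O)C(C(=O)C(C)C)=C3O | intermediate
13 | C4 epimer of 14: acetyl on the face of ring A turned toward ring B, trans to H-12 | CC(=O)[C@@H]1C[C@]23C(=O)[C@](C)(C[C@@H]2C1(C)C)C(=O)C(C(=O)C(C)C)=C3O | intermediate (not isolated)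
14 | acetylcyclopentane triketone: target without the C18 prenyl group, acetyl cis to H-12, triketone enolised | CC(=O)[C@H]1C[C@]23C(=O)[C@](C)(C[C@@H]2C1(C)C)C(=O)C(C(=O)C(C)C)=C3O | intermediate
15 | CNP0322535.2: as 14 with C18 quaternary, prenyl on the face of ring C syn to the C7 bridge and isobutyryl toward the C11–C12 bridge | CC(=O)[C@H]1C[C@]23C(=O)[C@](C)(C[C@@H]2C1(C)C)C(=O)[C@](CC=C(C)C)(C(=O)C(C)C)C3=O | target

Total steps: 8. Longest linear sequence: 8 steps (1 to 15).

Steps most likely to fail

Step 5. The condensation product may rest as the 2H-pyran, or be drained by conjugate addition to methacrolein or by an intramolecular ene reaction of the prenyl group with the alkylidene dione, because the tether forces the cycloaddition into the electronically mismatched orientation. Thermal [3,3] shifts of the prenyl group could also erode the C9 configuration. The fallback uses known chemistry and sets out from 7. C-prenylation at C6 (prenyl bromide, NaOMe, MeOH, 0 °C) should give the 4,6-diprenyl trione F1. Oxidative radical cyclisation with Mn(OAc)3·2H2O and Cu(OAc)2·H2O in AcOH, of the kind established for dearomatised diprenyl acylphloroglucinols, then forms C6–C12 and C13–C4 by two successive 5-exo closures from the C6 radical. Oxidation of the resulting tertiary radical to the alkene should give the isopropenyl tricycle F2 as both C4 epimers. Ozonolysis of the isopropenyl group (O3, CH2Cl2, −78 °C; PPh3) and equilibration with DBU converge on 14, where the fallback rejoins the route.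

Step 3. Facial discrimination at the methyl-bearing carbon may be insufficient, or alkylation may be diverted to oxygen or to the chlorine-bearing carbon. The fallback sets out from 4. Alkylative dearomatisation with prenyl bromide and NaOMe in MeOH should give the racemic chloro trione F3. Zinc in acetic acid then gives the racemic trione F4, and preparative chromatography on a chiral stationary phase delivers 7, where the fallback rejoins the route.

Step 6. Ozone may attack the enolised triketone in competition with the ring alkene, and the formyl carbon C5 may be lost by retro-Claisen cleavage before the aldol closure. The fallback sets out from 10. Dihydroxylation with OsO4 (cat.) and NMO in acetone/water should give the C2,C5-diol F5. Glycol cleavage with NaIO4 on silica in CH2Cl2 gives keto aldehyde 11, where the fallback rejoins the route; 11 is closed with acid as in step 6.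

Further compounds
F1 | step 5 | 2-isobutyryl-4-methyl-4,6-diprenylcyclohexane-1,3,5-trione, dienol form, quaternary carbon as in 7 | CC(C)C(=O)C1=C(O)C(CC=C(C)C)=C(O)[C@](C)(CC=C(C)C)C1=O
F2 | step 5 | C4-isopropenyl analogue of 14 (both C4 epimers) | CC(=C)C1C[C@]23C(=O)[C@](C)(C[C@@H]2C1(C)C)C(=O)C(C(=O)C(C)C)=C3O
F3 | step 3 | racemic 6 | CC(C)C(=O)C1=C(O)C(Cl)=C(O)C(C)(CC=C(C)C)C1=O
F4 | step 3 | racemic 7 | CC(C)C(=O)C1=C(O)CC(=O)C(C)(CC=C(C)C)C1=O
F5 | step 6 | C2,C5-diol of 10 (cis-diol, configuration at C2 and C5 immaterial) | CC1(O)C(O)[C@]23C(=O)[C@](C)(C[C@@H]2C(C)(C)C1)C(=O)C(C(=O)C(C)C)=C3O
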